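**Retrosynthetic overview** (target numbering: ring O1, C2 hemiketal, C3 CHBr, C4, C5, C6; side chain C7 (CCl), C8=C9 (CHBr))
- The strategy rests on C5 carrying two methylene arms, C4 (to C3) and C6 (to O1), while C3–C2(CH3)–O1 is the enolate of an acetoacetate.
- The only ring (oxane O1–C6) is closed by [3+3] annulation of tert-butyl acetoacetate with ICH2–C5H(CH2Cl)–C7: carbon takes the iodide arm (C3–C4), oxygen the chloride arm (O1–C6).
- The C2/C3 functionality follows by exchanging the C3 ester for bromine (bromodecarboxylation to the 3-bromo enol ether) and hydrating C2=C3.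
- The dielectrophile comes from (3S,4R)-3-chloro-3-methyl-4-vinylbutyrolactone: C=O becomes C8=C9 (Takai), OCH2 becomes C6, vinyl becomes C4.
- The lactone stereocentres: C5 by Rh/(R)-BINAP conjugate vinylation of furan-2(5H)-one, C7 by methylation and then enolate chlorination anti to vinyl.

Key step: step 9

Assumption: (R)-BINAP is taken to give the (R)-configured vinyl lactone, by analogy with the sense of aryl and alkenyl transfer to cyclic enones and unsaturated lactones with this ligand; the mirror-image ligand would be used if the sense were opposite.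
Remark: the oxygen-arm leaving group is chloride, because a sulfonate would be exchanged by the iodide ion released and would compete with the iodide for the enolate carbon, which would scramble C5.

Step 1
Reactants: 1 furan-2(5H)-one; 2 potassium vinyltrifluoroborate
Product: 3 (4R)-4-ethenyloxolan-2-one
Conditions: [Rh(cod)2]BF4 (3 mol %), (R)-BINAP (3.3 mol %), 2 (2 equiv), toluene/H2O (20:1), 105 °C
Reagents that add atoms: none
Why: Rhodium-catalysed asymmetric conjugate addition (Hayashi–Miyaura type) in which the vinylrhodium–BINAP species inserts the lactone C=C on one enantioface and water protonates the rhodium enolate, so the ligand sets C5 of the target as R.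

Step 2
Reactants: 3 (4R)-4-ethenyloxolan-2-one
Product: 5 (3S,4S)-4-ethenyl-3-methyloxolan-2-one, via lithium enolate 4 (not isolated)
Conditions: LDA (1.05 equiv), THF, −78 °C; MeI, −78 → −40 °C
Reagents that add atoms: iodomethane, CI
Why: Lactone enolate alkylation in which iodomethane enters anti to the vinyl group; because this centre is planarised again in step 3, the trans/cis outcome here does not affect the route.

Step 3
Reactants: 5 (3S,4S)-4-ethenyl-3-methyloxolan-2-one
Product: 7 (3S,4R)-3-chloro-4-ethenyl-3-methyloxolan-2-one, via lithium enolate 6 (not isolated)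
Conditions: LDA (1.1 equiv), THF, −78 °C; NCS, THF, −78 °C; aq. NH4Cl
Reagents that add atoms: N-chlorosuccinimide, O=C1CCC(=O)N1Cl
Why: Electrophilic chlorination of the tetrasubstituted enolate, in which allylic strain with the enolate methyl turns the vinyl group over one face and the reagent attacks the other, so chlorine ends trans and methyl cis to vinyl, which is (S)-C7 relative to (R)-C5.

Step 4
Reactants: 7 (3S,4R)-3-chloro-4-ethenyl-3-methyloxolan-2-one
Product: 8 (2RS,3S,4R)-3-chloro-4-ethenyl-3-methyloxolan-2-ol
Conditions: DIBAL-H (1.1 equiv), CH2Cl2, −78 °C; aq. Rochelle salt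
Reagents that add atoms: none
Why: Partial reduction of a lactone to the lactol, the tetrahedral aluminium hemiacetal surviving at low temperature until work-up, with the tertiary chloride and the vinyl group inert.

Step 5
Reactants: 8 (2RS,3S,4R)-3-chloro-4-ethenyl-3-methyloxolan-2-ol; 9 bromoform
Product: 11 (2R,3S,4E)-5-bromo-3-chloro-2-ethenyl-3-methylpent-4-en-1-ol, via hydroxy aldehyde 10 (not isolated)
Conditions: CrBr2 (8 equiv), CHBr3 (3 equiv), THF, 0 → 25 °C
Reagents that add atoms: none
Why: Takai–Utimoto haloolefination in which the geminal dichromium species from bromoform and divalent chromium adds to the aldehyde tautomer of the lactol and eliminates to the (E)-bromoalkene, the α-quaternary centre favouring E, CrBr2 avoiding chlorine incorporation, and the ring oxygen being released as the free C6 hydroxyl.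

Step 6
Reactants: 11 (2R,3S,4E)-5-bromo-3-chloro-2-ethenyl-3-methylpent-4-en-1-ol
Product: 12 (1E,3S,4R)-1-bromo-3-chloro-4-(chloromethyl)-3-methylhexa-1,5-diene
Conditions: PPh3, NCS, THF, 0 → 40 °C
Reagents that add atoms: N-chlorosuccinimide, O=C1CCC(=O)N1Cl
Why: Appel-type chlorination in which chloride displaces the alkoxyphosphonium ion of the primary alcohol by SN2, installing the slow leaving group of the oxygen arm (C6) without touching either stereocentre.

Step 7
Reactants: 12 (1E,3S,4R)-1-bromo-3-chloro-4-(chloromethyl)-3-methylhexa-1,5-diene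
Product: 15 (2R,3S,4E)-5-bromo-3-chloro-2-(chloromethyl)-3-methylpent-4-en-1-ol, via ozonide 13 (not isolated), via aldehyde 14 (not isolated)
Conditions: O3 (1 equiv), CH2Cl2, −78 °C; then NaBH4, MeOH, −78 → 0 °C
Reagents that add atoms: ozone, [O-][O+]=O
Why: Ozonolysis with reductive borohydride work-up, in which electrophilic ozone should select the monosubstituted vinyl group over the bromoalkene (deactivated by bromine and the adjacent C–Cl carbon) and cold borohydride reduces the β-chloro aldehyde before it can lose HCl.

Step 8
Reactants: 15 (2R,3S,4E)-5-bromo-3-chloro-2-(chloromethyl)-3-methylpent-4-en-1-ol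
Product: 16 (1E,3R,4R)-1-bromo-3-chloro-4-(chloromethyl)-5-iodo-3-methylpent-1-ene
Conditions: PPh3, I2, imidazole, CH2Cl2, 0 → 25 °C
Reagents that add atoms: iodine, II
Why: Appel iodination by SN2 displacement of the alkoxyphosphonium ion, giving the fast leaving group of the carbon arm (C4); the descriptor at C7 changes to R only because CH2I outranks the bromovinyl branch, not because the centre is touched.

Step 9
Reactants: 16 (1E,3R,4R)-1-bromo-3-chloro-4-(chloromethyl)-5-iodo-3-methylpent-1-ene; 17 tert-butyl acetoacetate
Product: 19 tert-butyl (3R)-3-[(2S,3E)-4-bromo-2-chlorobut-3-en-2-yl]-6-methyl-3,4-dihydro-2H-pyran-5-carboxylate, via 2-alkylacetoacetate 18 (not isolated)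
Conditions: 17 (1.5 equiv), Cs2CO3 (3 equiv), DMF, 25 °C until 16 is consumed; then 60 °C
Reagents that add atoms: none
Why: The caesium enolate of 17 attacks the iodomethyl arm through carbon by SN2 (C3–C4), and the enolate of the resulting 2-alkylacetoacetate 18 then displaces the primary chloride through oxygen (O1–C6). The closest known reaction is the C,O-dialkylation of acetoacetic esters by 1-bromo-3-chloropropane and related 1,3-dihalides to 6-methyl-3,4-dihydro-2H-pyran-5-carboxylates. The one ring is closed in the 6-exo-tet mode through oxygen, the 4-exo-tet closure through carbon to a cyclobutane being much slower. No stereocentre is created, since C5 and C7 are spectators and the acetoacetate carbon ends sp2. The step needs site selectivity between the two arms, because the arm taken by carbon becomes C4 and so fixes the sense of C5; this is secured by the large rate difference between iodide and chloride toward the soft enolate carbon, by the inertness of the alkyl chloride to the iodide ion released, and by finishing the carbon alkylation at 25 °C before warming. The ester holds the double bond between C2 and C3 and is the handle later exchanged for bromine.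

Step 10
Reactants: 19 tert-butyl (3R)-3-[(2S,3E)-4-bromo-2-chlorobut-3-en-2-yl]-6-methyl-3,4-dihydro-2H-pyran-5-carboxylate
Product: 21 (3R)-3-[(2S,3E)-4-bromo-2-chlorobut-3-en-2-yl]-6-methyl-3,4-dihydro-2H-pyran-5-carboxylic acid, via silyl ester 20 (not isolated)
Conditions: TMSOTf (2 equiv), 2,6-lutidine (3 equiv), CH2Cl2, 0 °C; aq. NaH2PO4 work-up
Reagents that add atoms: none
Why: Silyl triflate-mediated cleavage of a tert-butyl ester (O-silylation of the vinylogous carbonate carbonyl, loss of the tert-butyl cation as isobutene, hydrolysis of the silyl ester on work-up) in a buffered, non-ionising medium that should spare the enol ether and the tertiary allylic chloride.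

Step 11
Reactants: 21 (3R)-3-[(2S,3E)-4-bromo-2-chlorobut-3-en-2-yl]-6-methyl-3,4-dihydro-2H-pyran-5-carboxylic acid
Product: 22 (3R)-5-bromo-3-[(2S,3E)-4-bromo-2-chlorobut-3-en-2-yl]-6-methyl-3,4-dihydro-2H-pyran
Conditions: NBS (1.0 equiv), Et3N (10 mol %), CH2Cl2 (anhydrous), 0 °C
Reagents that add atoms: N-bromosuccinimide, O=C1CCC(=O)N1Br
Why: Hunsdiecker-type ipso-bromodecarboxylation of a β-oxygenated acrylic acid, in which bromonium transfer to the carboxyl-bearing carbon (C3 of the target) gives an oxocarbenium–carboxylate zwitterion that loses CO2 and restores the enol ether with bromine in place of the carboxyl group, anhydrous conditions preventing hydration before decarboxylation.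

Step 12
Reactants: 22 (3R)-5-bromo-3-[(2S,3E)-4-bromo-2-chlorobut-3-en-2-yl]-6-methyl-3,4-dihydro-2H-pyran
Product: 23 (2R,3S,5R)-3-bromo-5-[(2S,3E)-4-bromo-2-chlorobut-3-en-2-yl]-2-methyloxan-2-ol
Conditions: HCl (0.1 M), THF/H2O (9:1), 0 °C
Reagents that add atoms: water, O
Why: Acid-catalysed hydration of an enol ether, in which protonation at C3 of the half-chair with the C5 side chain pseudoequatorial should occur axially through a chair-like transition state on the face away from the side chain, leaving bromine equatorial and cis to it (3S), while the hemiketal equilibrates at C2 to the anomer with axial hydroxyl and equatorial methyl (2R) and the bromide-free dilute acid should not epimerise C3.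

**Compound list**
1 | furan-2(5H)-one | O=C1OCC=C1 | starting material
2 | potassium vinyltrifluoroborate | C=C[B-](F)(F)F.[K+] | starting material
3 | (4R)-4-ethenyloxolan-2-one | O=C1C[C@H](C=C)CO1 | intermediate
4 | lithium (3S)-3-ethenyl-2,3-dihydrofuran-5-olate (lithium enolate of 3) | [Li]OC1=C[C@H](C=C)CO1 | intermediate (not isolated)
5 | (3S,4S)-4-ethenyl-3-methyloxolan-2-one | C[C@@H]1C(=O)OC[C@H]1C=C | intermediate
6 | lithium (3S)-3-ethenyl-4-methyl-2,3-dihydrofuran-5-olate (lithium enolate of 5) | [Li]OC1=C(C)[C@H](C=C)CO1 | intermediate (not isolated)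
7 | (3S,4R)-3-chloro-4-ethenyl-3-methyloxolan-2-one | C[C@@]1(Cl)C(=O)OC[C@H]1C=C | intermediate
8 | (2RS,3S,4R)-3-chloro-4-ethenyl-3-methyloxolan-2-ol (lactol, anomer mixture) | C[C@@]1(Cl)C(O)OC[C@H]1C=C | intermediate
9 | bromoform | BrC(Br)Br | starting material
10 | (2S,3R)-2-chloro-3-(hydroxymethyl)-2-methylpent-4-enal (open form of 8) | OC[C@@H](C=C)[C@](C)(Cl)C=O | intermediate (not isolated)
11 | (2R,3S,4E)-5-bromo-3-chloro-2-ethenyl-3-methylpent-4-en-1-ol | OC[C@@H](C=C)[C@](C)(Cl)/C=C/Br | intermediate
12 | (1E,3S,4R)-1-bromo-3-chloro-4-(chloromethyl)-3-methylhexa-1,5-diene | ClC[C@@H](C=C)[C@](C)(Cl)/C=C/Br | intermediate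
13 | 3-[(2R,3S,4E)-5-bromo-1,3-dichloro-3-methylpent-4-en-2-yl]-1,2,4-trioxolane (ozonide, epimers at the ring carbon) | ClC[C@@H](C1OCOO1)[C@](C)(Cl)/C=C/Br | intermediate (not isolated)
14 | (2R,3S,4E)-5-bromo-3-chloro-2-(chloromethyl)-3-methylpent-4-enal | ClC[C@@H](C=O)[C@](C)(Cl)/C=C/Br | intermediate (not isolated)
15 | (2R,3S,4E)-5-bromo-3-chloro-2-(chloromethyl)-3-methylpent-4-en-1-ol | ClC[C@@H](CO)[C@](C)(Cl)/C=C/Br | intermediate
16 | (1E,3R,4R)-1-bromo-3-chloro-4-(chloromethyl)-5-iodo-3-methylpent-1-ene | ClC[C@@H](CI)[C@](C)(Cl)/C=C/Br | intermediate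
17 | tert-butyl acetoacetate | CC(=O)CC(=O)OC(C)(C)C | starting material
18 | tert-butyl (4R,5S,6E)-2-acetyl-7-bromo-5-chloro-4-(chloromethyl)-5-methylhept-6-enoate (C2 epimers) | ClC[C@@H](CC(C(C)=O)C(=O)OC(C)(C)C)[C@](C)(Cl)/C=C/Br | intermediate (not isolated)
19 | tert-butyl (3R)-3-[(2S,3E)-4-bromo-2-chlorobut-3-en-2-yl]-6-methyl-3,4-dihydro-2H-pyran-5-carboxylate | CC1=C(C(=O)OC(C)(C)C)C[C@H](CO1)[C@](C)(Cl)/C=C/Br | intermediate
20 | trimethylsilyl (3R)-3-[(2S,3E)-4-bromo-2-chlorobut-3-en-2-yl]-6-methyl-3,4-dihydro-2H-pyran-5-carboxylate | CC1=C(C(=O)O[Si](C)(C)C)C[C@H](CO1)[C@](C)(Cl)/C=C/Br | intermediate (not isolated)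
21 | (3R)-3-[(2S,3E)-4-bromo-2-chlorobut-3-en-2-yl]-6-methyl-3,4-dihydro-2H-pyran-5-carboxylic acid | CC1=C(C(=O)O)C[C@H](CO1)[C@](C)(Cl)/C=C/Br | intermediate
22 | (3R)-5-bromo-3-[(2S,3E)-4-bromo-2-chlorobut-3-en-2-yl]-6-methyl-3,4-dihydro-2H-pyran | CC1=C(Br)C[C@H](CO1)[C@](C)(Cl)/C=C/Br | intermediate
23 | (2R,3S,5R)-3-bromo-5-[(2S,3E)-4-bromo-2-chlorobut-3-en-2-yl]-2-methyloxan-2-ol | C[C@@](Cl)(/C=C/Br)[C@H]1CO[C@@](C)(O)[C@@H](Br)C1 | target

**Step count and risks**
Total steps: 12. Longest linear sequence: 12 steps, from furan-2(5H)-one 1; compounds 2, 9 and 17 enter directly.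

Steps most likely to fail:

Step 9. The fidelity between the two arms may be lost (carbon attack at the chloromethyl arm, oxygen-first alkylation at the iodomethyl arm, or halide exchange before alkylation), which would erode the configuration at C5. The oxygen closure at the β-branched chloride may also be slow enough for dehydrochlorination at C7 or intermolecular dialkylation to compete. The fallback sets out from 11 and comes back at 19, and closes the O1–C2 bond by hemiketalisation and dehydration instead of O-alkylation. Alcohol 11 would be silylated (TBSCl, imidazole) to the silyl ether F1. Selective ozonolysis with borohydride work-up would give the alcohol F2, and Appel iodination the iodide F3. The caesium enolate of 17 would be C-alkylated by F3 in a single displacement, with no second leaving group present, to the 2-alkylacetoacetate F4. HF·pyridine would remove the silyl group to give the hydroxy keto ester F5, in equilibrium with its cyclic hemiketal. Catalytic PPTS in benzene over 4 Å molecular sieves would dehydrate the hemiketal to 19.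

Step 5. The α-quaternary lactol may open too slowly, so that the dichromium reagent decays, and long exposure to excess divalent chromium may cleave the tertiary (then allylic) chloride reductively or scramble halogens. The fallback sets out from 7 and comes back at 11, and delivers the aldehyde as a free open-chain species. Lactone 7 would be opened with Me2AlN(OMe)Me (from AlMe3 and MeNHOMe·HCl) to the hydroxy Weinreb amide F6. This would be silylated at once (TESCl, imidazole) to the silyl ether F7 and reduced with DIBAL-H at −78 °C to the aldehyde F8. F8 would be olefinated with CrBr2/CHBr3 with short contact time to the bromoalkene F9, and PPTS in methanol would remove the silyl group to give 11.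

Step 12. The facial selectivity of protonation at C3 may be poor, or hydration of the bromine-deactivated enol ether may be slow enough for solvolysis of the tertiary allylic chloride to compete. The fallback sets out from 22 and comes back at 23, and puts C3 under thermodynamic control with recycling instead of kinetic protonation. The hydration of 22 would be run to completion and the C3 epimer F10 separated from 23. F10 would be equilibrated at C3 by bromide exchange (LiBr, acetone, 25 °C; SN2 inversion on the open-chain α-bromo ketone), the mixture separated again and recovered F10 resubmitted. The position of this equilibrium is not known in advance, so several cycles may be needed.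

**Further compounds**
F1 | step 9 | tert-butyl{[(2R,3S,4E)-5-bromo-3-chloro-2-ethenyl-3-methylpent-4-en-1-yl]oxy}dimethylsilane | CC(C)(C)[Si](C)(C)OC[C@@H](C=C)[C@](C)(Cl)/C=C/Br
F2 | step 9 | (2R,3S,4E)-5-bromo-2-({[tert-butyl(dimethyl)silyl]oxy}methyl)-3-chloro-3-methylpent-4-en-1-ol | CC(C)(C)[Si](C)(C)OC[C@@H](CO)[C@](C)(Cl)/C=C/Br
F3 | step 9 | tert-butyl{[(2R,3R,4E)-5-bromo-3-chloro-2-(iodomethyl)-3-methylpent-4-en-1-yl]oxy}dimethylsilane | CC(C)(C)[Si](C)(C)OC[C@@H](CI)[C@](C)(Cl)/C=C/Br
F4 | step 9 | tert-butyl (4R,5S,6E)-2-acetyl-7-bromo-4-({[tert-butyl(dimethyl)silyl]oxy}methyl)-5-chloro-5-methylhept-6-enoate | CC(C)(C)[Si](C)(C)OC[C@@H](CC(C(C)=O)C(=O)OC(C)(C)C)[C@](C)(Cl)/C=C/Br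
F5 | step 9 | tert-butyl (4R,5S,6E)-2-acetyl-7-bromo-5-chloro-4-(hydroxymethyl)-5-methylhept-6-enoate | OC[C@@H](CC(C(C)=O)C(=O)OC(C)(C)C)[C@](C)(Cl)/C=C/Br
F6 | step 5 | (2S,3R)-2-chloro-3-(hydroxymethyl)-N-methoxy-N,2-dimethylpent-4-enamide | OC[C@@H](C=C)[C@](C)(Cl)C(=O)N(C)OC
F7 | step 5 | (2S,3R)-2-chloro-N-methoxy-N,2-dimethyl-3-{[(triethylsilyl)oxy]methyl}pent-4-enamide | CC[Si](CC)(CC)OC[C@@H](C=C)[C@](C)(Cl)C(=O)N(C)OC
F8 | step 5 | (2S,3R)-2-chloro-2-methyl-3-{[(triethylsilyl)oxy]methyl}pent-4-enal | CC[Si](CC)(CC)OC[C@@H](C=C)[C@](C)(Cl)C=O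
F9 | step 5 | {[(2R,3S,4E)-5-bromo-3-chloro-2-ethenyl-3-methylpent-4-en-1-yl]oxy}triethylsilane | CC[Si](CC)(CC)OC[C@@H](C=C)[C@](C)(Cl)/C=C/Br
F10 | step 12 | (2R,3R,5R)-3-bromo-5-[(2S,3E)-4-bromo-2-chlorobut-3-en-2-yl]-2-methyloxan-2-ol | C[C@@](Cl)(/C=C/Br)[C@H]1CO[C@@](C)(O)[C@H](Br)C1
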